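**Retrosynthetic overview**

- Feature: in the naphthalene (ring B = C1 to C4 with the aryl ring C on C1, methyls on C2 and C3; ring A = C5 to C8), ring A carries C5-OMe, C6-OH, C7-OMe and C8-H in a row. This run maps onto an aryl ketene plus alkyne benzannulation: C5 is the ketene carbonyl carbon, C6 and C7 are the alkyne carbons, C8 is the ketene CH.
- End game: the C6 hydroxyl comes from a C6 silyl group (Tamao–Fleming), the C5 methyl ether from the C5 naphthol, the ring C phenol from its benzyl ether.
- Key disconnection: ring A (C8–C8a by aryl migration, C5–C6, C7–C8, C5–C4a) from a biaryl diazomethyl ketone and the silyl ynol ether MeOC≡C–SiMe2Bn.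
- The diazoketone comes from a biaryl acid made by Suzuki coupling of 2-iodo-3,4-dimethylbenzoic acid (ring B) with a ring C boronate; the ynol ether comes from chloroacetaldehyde dimethyl acetal and the chlorosilane.
- Ring order: rings B and C are bought as arenes and joined first; ring A is formed last.

Key step: step 7

Remark on the chemistry: ring C is symmetric about the biaryl axis, so the target has no stereogenic element; the transient intermediates 15 and 17 are racemic. Naphthalene names below use the numbering of the overview (C1 aryl, C5/C6/C7 oxygenated).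

**Route**

Step 1
Reactants: 1 2-amino-3,4-dimethylbenzoic acid
Product: 3 2-iodo-3,4-dimethylbenzoic acid, via diazonium chloride 2 (not isolated)
Conditions: NaNO2, aq. HCl, 0 °C; then KI, H2O, 0 → 50 °C
Reagents that add atoms: potassium iodide, [K+].[I-]
Why: Sandmeyer-type iodination: diazotisation of the aniline and displacement of N2 by iodide, which needs no copper, while the acid and the two methyl groups are untouched.

Step 2
Reactants: 4 4-bromo-2,6-dimethoxyphenol
Product: 5 2-(benzyloxy)-5-bromo-1,3-dimethoxybenzene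
Conditions: BnBr, K2CO3, DMF, 50 °C
Reagents that add atoms: benzyl bromide, BrCc1ccccc1
Why: Williamson ether synthesis: the phenoxide is alkylated by benzyl bromide, and the benzyl ether then shields the ring C phenol from ketene acylation in step 7 and from methylation in step 8.

Step 3
Reactants: 5 2-(benzyloxy)-5-bromo-1,3-dimethoxybenzene
Product: 6 2-(4-benzyloxy-3,5-dimethoxyphenyl)-4,4,5,5-tetramethyl-1,3,2-dioxaborolane
Conditions: B2pin2, Pd(dppf)Cl2 (cat.), KOAc, 1,4-dioxane, 90 °C
Reagents that add atoms: bis(pinacolato)diboron, CC1(C)OB(OC1(C)C)B1OC(C)(C)C(C)(C)O1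
Why: Miyaura borylation of an aryl bromide with no substituent next to bromine, in which KOAc activates the diboron without promoting biaryl homocoupling.

Step 4
Reactants: 3 2-iodo-3,4-dimethylbenzoic acid; 6 2-(4-benzyloxy-3,5-dimethoxyphenyl)-4,4,5,5-tetramethyl-1,3,2-dioxaborolane
Product: 7 2-(4-benzyloxy-3,5-dimethoxyphenyl)-3,4-dimethylbenzoic acid
Conditions: Pd(OAc)2 (cat.), SPhos, K3PO4 (4 equiv), 1,4-dioxane/H2O, 90 °C; then aq. HCl
Reagents that add atoms: none
Why: Suzuki–Miyaura coupling in which the bulky electron-rich SPhos ligand drives oxidative addition and reductive elimination at the iodide flanked by carboxylate and methyl, the unhindered boronate transmetalates readily, and the carboxylate is tolerated in aqueous base.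

Step 5
Reactants: 7 2-(4-benzyloxy-3,5-dimethoxyphenyl)-3,4-dimethylbenzoic acid
Product: 9 2-diazo-1-[2-(4-benzyloxy-3,5-dimethoxyphenyl)-3,4-dimethylphenyl]ethanone, via acid chloride 8 (not isolated)
Conditions: (COCl)2, DMF (cat.), CH2Cl2, 0 °C → rt, evaporate; then CH2N2 (excess), Et2O/THF, 0 °C
Reagents that add atoms: diazomethane, C=[N+]=[N-]
Why: Acylation of diazomethane by the acid chloride (first stage of the Arndt–Eistert sequence), with excess diazomethane removing HCl as chloromethane so that the diazoketone is not converted to a chloromethyl ketone.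

Step 6
Reactants: 10 chloroacetaldehyde dimethyl acetal; 11 benzylchlorodimethylsilane
Product: 13 benzyl(methoxyethynyl)dimethylsilane, via lithium methoxyacetylide 12 (not isolated)
Conditions: Et2NH, n-BuLi (3 equiv each), THF, 0 °C; then 11, −78 °C → rt
Reagents that add atoms: none
Why: Lithium diethylamide removes methanol and then HCl from the chloroacetal and deprotonates the resulting methoxyacetylene, and the lithium acetylide is silylated at carbon by the chlorosilane (alkynyl anion silylation).

Step 7
Reactants: 9 2-diazo-1-[2-(4-benzyloxy-3,5-dimethoxyphenyl)-3,4-dimethylphenyl]ethanone; 13 benzyl(methoxyethynyl)dimethylsilane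
Product: 18 6-[benzyl(dimethyl)silyl]-1-(4-benzyloxy-3,5-dimethoxyphenyl)-7-methoxy-2,3-dimethylnaphthalen-5-ol, via aryl ketene 14 (not isolated), via cyclobutenone 15 (not isolated), via silyl vinylketene 16 (not isolated), via dienone 17 (not isolated)
Conditions: 13 (2.5 equiv), hν (300 nm, Pyrex), ClCH2CH2Cl, rt; then 80 °C
Reagents that add atoms: none
Why: Light expels N2 from 9 and ring B migrates to the former diazo carbon (Wolff rearrangement) to give aryl ketene 14, whose carbonyl carbon is attacked by the silicon-bearing, methoxy-activated alkyne carbon of 13, so that (2+2) closure gives cyclobutenone 15 with C5–C6 and C7–C8 in place. Warming opens 15 by four-electron conrotatory cleavage to vinylketene 16, and ring A then closes by a six-electron disrotatory electrocyclization of the ketene carbon C5 onto C4a of ring B to give dienone 17, which tautomerises to naphthol 18. This is the Danheiser benzannulation in its diazoketone (second-generation) form, established for aryl diazomethyl ketones with alkoxy-, siloxy- and amino-substituted alkynes. No stereocentre survives, since the sp3 carbons of 15 and 17 are racemic and are erased on aromatisation. The step needs one orientation in the (2+2) addition, secured by the polarisation of the ynol ether (positive charge develops on the methoxy carbon, beta to silicon); closure at C4a only, secured because the other ortho position of ring B carries ring C; and capture of 14 by the alkyne ahead of attack by ring C or by product 18, secured by the excess of 13 and because closure onto ring C would cost the aromaticity of two rings.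

Step 8
Reactants: 18 6-[benzyl(dimethyl)silyl]-1-(4-benzyloxy-3,5-dimethoxyphenyl)-7-methoxy-2,3-dimethylnaphthalen-5-ol
Product: 19 benzyl[1-(4-benzyloxy-3,5-dimethoxyphenyl)-5,7-dimethoxy-2,3-dimethylnaphthalen-6-yl]dimethylsilane
Conditions: MeI, K2CO3, DMF, 40 °C
Reagents that add atoms: iodomethane, CI
Why: Williamson methylation of the only free hydroxyl, whose phenoxide is still reachable by the small electrophile despite the neighbouring silyl group, while the aryl–silicon bond is stable to carbonate in an aprotic solvent.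

Step 9
Reactants: 19 benzyl[1-(4-benzyloxy-3,5-dimethoxyphenyl)-5,7-dimethoxy-2,3-dimethylnaphthalen-6-yl]dimethylsilane
Product: 21 1-(4-benzyloxy-3,5-dimethoxyphenyl)-5,7-dimethoxy-2,3-dimethylnaphthalen-6-ol, via silanol 20 (not isolated)
Conditions: TBAF (3 equiv), THF, 0 °C → rt; then KHCO3, 30% aq. H2O2, MeOH, rt → 40 °C
Reagents that add atoms: hydrogen peroxide, OO
Why: Tamao–Fleming oxidation: fluoride attacks silicon and expels the benzyl group as toluene to unmask a silanol, which H2O2 oxidises with migration of the electron-rich aryl group from silicon to oxygen, so the hydroxyl appears exactly at C6.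

Step 10
Reactants: 21 1-(4-benzyloxy-3,5-dimethoxyphenyl)-5,7-dimethoxy-2,3-dimethylnaphthalen-6-ol
Product: 22 sacidumlignan A
Conditions: H2 (1 atm), Pd/C (10%), EtOAc/MeOH, rt
Reagents that add atoms: none
Why: Hydrogenolysis of the benzyl ether over palladium on carbon, under which the naphthalene, the methyl ethers and the free C6 phenol are inert.

**Compound list**

1 | 2-amino-3,4-dimethylbenzoic acid | Cc1ccc(C(=O)O)c(N)c1C | starting material
2 | 2-carboxy-5,6-dimethylbenzenediazonium chloride | Cc1ccc(C(=O)O)c([N+]#N)c1C.[Cl-] | intermediate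
3 | 2-iodo-3,4-dimethylbenzoic acid | Cc1ccc(C(=O)O)c(I)c1C | intermediate
4 | 4-bromo-2,6-dimethoxyphenol | COc1cc(Br)cc(OC)c1O | starting material
5 | 2-(benzyloxy)-5-bromo-1,3-dimethoxybenzene | COc1cc(Br)cc(OC)c1OCc1ccccc1 | intermediate
6 | 2-(4-benzyloxy-3,5-dimethoxyphenyl)-4,4,5,5-tetramethyl-1,3,2-dioxaborolane | COc1cc(B2OC(C)(C)C(C)(C)O2)cc(OC)c1OCc1ccccc1 | intermediate
7 | 2-(4-benzyloxy-3,5-dimethoxyphenyl)-3,4-dimethylbenzoic acid | Cc1ccc(C(=O)O)c(-c2cc(OC)c(OCc3ccccc3)c(OC)c2)c1C | intermediate
8 | 2-(4-benzyloxy-3,5-dimethoxyphenyl)-3,4-dimethylbenzoyl chloride | Cc1ccc(C(=O)Cl)c(-c2cc(OC)c(OCc3ccccc3)c(OC)c2)c1C | intermediate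
9 | 2-diazo-1-[2-(4-benzyloxy-3,5-dimethoxyphenyl)-3,4-dimethylphenyl]ethanone | [N-]=[N+]=CC(=O)c1ccc(C)c(C)c1-c1cc(OC)c(OCc2ccccc2)c(OC)c1 | intermediate
10 | chloroacetaldehyde dimethyl acetal | COC(CCl)OC | starting material
11 | benzylchlorodimethylsilane | C[Si](C)(Cl)Cc1ccccc1 | starting material
12 | lithium methoxyacetylide | [Li]C#COC | intermediate
13 | benzyl(methoxyethynyl)dimethylsilane | COC#C[Si](C)(C)Cc1ccccc1 | intermediate
14 | 2-[2-(4-benzyloxy-3,5-dimethoxyphenyl)-3,4-dimethylphenyl]ethenone (aryl ketene) | O=C=Cc1ccc(C)c(C)c1-c1cc(OC)c(OCc2ccccc2)c(OC)c1 | intermediate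
15 | 4-[2-(4-benzyloxy-3,5-dimethoxyphenyl)-3,4-dimethylphenyl]-2-[benzyl(dimethyl)silyl]-3-methoxycyclobut-2-en-1-one (racemic) | O=C1C([Si](C)(C)Cc2ccccc2)=C(OC)C1c1ccc(C)c(C)c1-c1cc(OC)c(OCc2ccccc2)c(OC)c1 | intermediate
16 | 2-[benzyl(dimethyl)silyl]-4-[2-(4-benzyloxy-3,5-dimethoxyphenyl)-3,4-dimethylphenyl]-3-methoxybuta-1,3-dien-1-one (aryl cis to the ketene carbon across C3=C4) | O=C=C([Si](C)(C)Cc1ccccc1)/C(OC)=C\c1ccc(C)c(C)c1-c1cc(OC)c(OCc2ccccc2)c(OC)c1 | intermediate
17 | 6-[benzyl(dimethyl)silyl]-1-(4-benzyloxy-3,5-dimethoxyphenyl)-7-methoxy-2,3-dimethyl-4aH-naphthalen-5-one (racemic at C4a) | O=C1C([Si](C)(C)Cc2ccccc2)=C(OC)C=C2C(-c3cc(OC)c(OCc4ccccc4)c(OC)c3)=C(C)C(C)=CC12 | intermediate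
18 | 6-[benzyl(dimethyl)silyl]-1-(4-benzyloxy-3,5-dimethoxyphenyl)-7-methoxy-2,3-dimethylnaphthalen-5-ol | COc1cc2c(-c3cc(OC)c(OCc4ccccc4)c(OC)c3)c(C)c(C)cc2c(O)c1[Si](C)(C)Cc1ccccc1 | intermediate
19 | benzyl[1-(4-benzyloxy-3,5-dimethoxyphenyl)-5,7-dimethoxy-2,3-dimethylnaphthalen-6-yl]dimethylsilane | COc1cc2c(-c3cc(OC)c(OCc4ccccc4)c(OC)c3)c(C)c(C)cc2c(OC)c1[Si](C)(C)Cc1ccccc1 | intermediate
20 | [1-(4-benzyloxy-3,5-dimethoxyphenyl)-5,7-dimethoxy-2,3-dimethylnaphthalen-6-yl]dimethylsilanol | COc1cc2c(-c3cc(OC)c(OCc4ccccc4)c(OC)c3)c(C)c(C)cc2c(OC)c1[Si](C)(C)O | intermediate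
21 | 1-(4-benzyloxy-3,5-dimethoxyphenyl)-5,7-dimethoxy-2,3-dimethylnaphthalen-6-ol | COc1cc2c(-c3cc(OC)c(OCc4ccccc4)c(OC)c3)c(C)c(C)cc2c(OC)c1O | intermediate
22 | sacidumlignan A, 1-(4-hydroxy-3,5-dimethoxyphenyl)-5,7-dimethoxy-2,3-dimethylnaphthalen-6-ol | COc1cc(-c2c(C)c(C)cc3c(OC)c(O)c(OC)cc23)cc(OC)c1O | target

**Step count and risks**

Total step count: 10. Longest linear sequence: 8 steps (steps 2, 3, 4, 5, 7, 8, 9, 10, from compound 4).

Steps most likely to fail:

1. Step 7 (benzannulation). The ketene may be used up before it meets the alkyne, by acylating the naphthol as it forms, by attack of the electron-rich ring C or by dimerisation, and the light may degrade the silyl naphthol. The fallback sets out from 9 and comes back at 18, generating the ketene in the dark and running the cascade in stages. Wolff rearrangement of 9 with catalytic AgO2CPh and Et3N in aqueous THF should give [2-(4-benzyloxy-3,5-dimethoxyphenyl)-3,4-dimethylphenyl]acetic acid F1. Oxalyl chloride with catalytic DMF converts it to [2-(4-benzyloxy-3,5-dimethoxyphenyl)-3,4-dimethylphenyl]acetyl chloride F2. Slow addition of Et3N to F2 and an excess of 13 in toluene at 0 °C forms ketene 14 by dehydrochlorination and traps it as cyclobutenone 15, which is isolated. Heating 15 alone in toluene at 110 °C, with no ketene left to acylate the product, should give 18 through 16 and 17.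

2. Step 9 (silicon to oxygen at C6). Fluoride may expel the aryl group from silicon in place of benzyl, because the two flanking methoxy groups stabilise negative charge at C6; this protodesilylation would remove the oxidation handle. The fallback sets out from 19 and comes back at 21, and uses that same position as an acidic C–H. Ipso protonation of 19 with CF3CO2H in CH2Cl2 at 0 °C gives 1-(4-benzyloxy-3,5-dimethoxyphenyl)-5,7-dimethoxy-2,3-dimethylnaphthalene F3. n-BuLi/TMEDA in THF at −20 °C removes the C6 proton, the only one lying between two methoxy groups, to give the C6 aryllithium F4 (directed ortho-metalation). B(OMe)3 converts it to the dimethyl arylboronate F5, which NaOH/H2O2 oxidises in the same flask to 21.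

3. Step 5 (diazoketone). The acid chloride may acylate ring C intramolecularly to a fluorenone, or HCl may add to the diazoketone to give a chloromethyl ketone. The fallback sets out from 7 and comes back at 9, avoiding both the acid chloride and diazomethane. MeLi (2.2 equiv) in THF at 0 °C converts 7 to the methyl ketone 1-[2-(4-benzyloxy-3,5-dimethoxyphenyl)-3,4-dimethylphenyl]ethanone F6. LiN(SiMe3)2 and then CF3CO2CH2CF3 at −78 °C give the trifluoroacetyl ketone 1-[2-(4-benzyloxy-3,5-dimethoxyphenyl)-3,4-dimethylphenyl]-4,4,4-trifluorobutane-1,3-dione F7. Methanesulfonyl azide, Et3N and water in MeCN at rt then effect detrifluoroacetylative diazo transfer to 9.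

**Further compounds**

F1 | step 7 | [2-(4-benzyloxy-3,5-dimethoxyphenyl)-3,4-dimethylphenyl]acetic acid | OC(=O)Cc1ccc(C)c(C)c1-c1cc(OC)c(OCc2ccccc2)c(OC)c1
F2 | step 7 | [2-(4-benzyloxy-3,5-dimethoxyphenyl)-3,4-dimethylphenyl]acetyl chloride | ClC(=O)Cc1ccc(C)c(C)c1-c1cc(OC)c(OCc2ccccc2)c(OC)c1
F3 | step 9 | 1-(4-benzyloxy-3,5-dimethoxyphenyl)-5,7-dimethoxy-2,3-dimethylnaphthalene | COc1cc(OC)c2cc(C)c(C)c(-c3cc(OC)c(OCc4ccccc4)c(OC)c3)c2c1
F4 | step 9 | [1-(4-benzyloxy-3,5-dimethoxyphenyl)-5,7-dimethoxy-2,3-dimethylnaphthalen-6-yl]lithium | COc1cc2c(-c3cc(OC)c(OCc4ccccc4)c(OC)c3)c(C)c(C)cc2c(OC)c1[Li]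
F5 | step 9 | dimethyl [1-(4-benzyloxy-3,5-dimethoxyphenyl)-5,7-dimethoxy-2,3-dimethylnaphthalen-6-yl]boronate | COc1cc2c(-c3cc(OC)c(OCc4ccccc4)c(OC)c3)c(C)c(C)cc2c(OC)c1B(OC)OC
F6 | step 5 | 1-[2-(4-benzyloxy-3,5-dimethoxyphenyl)-3,4-dimethylphenyl]ethanone | CC(=O)c1ccc(C)c(C)c1-c1cc(OC)c(OCc2ccccc2)c(OC)c1
F7 | step 5 | 1-[2-(4-benzyloxy-3,5-dimethoxyphenyl)-3,4-dimethylphenyl]-4,4,4-trifluorobutane-1,3-dione | O=C(CC(=O)C(F)(F)F)c1ccc(C)c(C)c1-c1cc(OC)c(OCc2ccccc2)c(OC)c1
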